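**Plan**

- Retrosynthesis: the C7–CH3 bond is cut first (enol triflate of a spiro ketone). Then the C6–C1 bond of ring B is returned to C7 and the C3–Cl bond is exchanged for a C7–O–C3 ether bridge, which unravels ring B into the cycloheptane of a cis-fused bicyclo[5.4.0]undecane. Further cuts: C2–Br/C3–O (bromoetherification), C2=C3 (metathesis), C7–C1 (allyl addition), C6–Cl and C5–C4 (conjugate allylation/chlorination), C6–C11 (bromonium cyclization), C8–C9 (dianion alkylation).
- Forward: ring A is closed first by a bromonium-ion cyclization; a seven-membered ring (C7, C1–C6) is fused to it by metathesis and bridged by oxygen; ring B arises last from that ring by contraction; methylation at C7 ends the route.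
- Enabling feature: the spiro carbon C6 is bonded to C7, which can carry oxygen, and lies 1,4 to the chloride carbon C3 across ring B. One C7 oxygen can therefore first be tied to C3 (fixing C2 and C3 relative to C6) and then push C1 from C7 onto C6.
- Stereochemistry: C10 comes from a catalytic enantioselective bromochlorination and is kept through an enantiospecific bromonium ion. It is relayed to C6 by axial chlorination trans to the C10 bromide, allyl addition anti to C–Cl, and an antiperiplanar 1,2-shift with inversion. C2 and C3 come from the tethered anti bromoetherification and a chloride-for-oxygen exchange with retention.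

Key step: step 10

Remark: atom numbers in the Why lines follow the target skeleton (C1–C5 ring B, C6 spiro carbon, C7–C11 ring A; C7 carries the methyl group, C10 the ring-A bromine, C11 the gem-dimethyl group) and are kept for all intermediates.
Assumption: the ligand enantiomer that gives the (2S)-bromochloride is used, and ring A reacts in the chair with the C10 bromine equatorial in steps 6 and 7.

**Step 1**
Reactants: 1 3-methylbut-2-en-1-ol (prenol)
Product: 2 (2S)-2-bromo-3-chloro-3-methylbutan-1-ol
Conditions: NBS, ClTi(Oi-Pr)3, chiral tridentate Schiff-base ligand (20 mol %), hexanes, −20 °C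
Reagents that add atoms: N-bromosuccinimide O=C1CCC(=O)N1Br; chlorotitanium triisopropoxide CC(C)O[Ti](Cl)(OC(C)C)OC(C)C
Why: Catalytic enantioselective bromochlorination of an allylic alcohol: the alkoxide binds to the chiral titanium complex, which selects the alkene face for bromonium formation and delivers chloride to the distal tertiary carbon (anti addition), so the single stereocenter (later C10) is set by the ligand.

**Step 2**
Reactants: 2 (2S)-2-bromo-3-chloro-3-methylbutan-1-ol
Product: 3 (2S)-2-bromo-3-chloro-3-methylbutyl trifluoromethanesulfonate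
Conditions: Tf2O, 2,6-lutidine, CH2Cl2, −78 °C
Reagents that add atoms: trifluoromethanesulfonic anhydride O=S(=O)(OS(=O)(=O)C(F)(F)F)C(F)(F)F
Why: Sulfonylation of a primary alcohol with Tf2O and a pyridine base; the adjacent stereocenter is not involved.

**Step 3**
Reactants: 3 (2S)-2-bromo-3-chloro-3-methylbutyl trifluoromethanesulfonate; 4 tert-butyl 3-oxobutanoate
Product: 5 tert-butyl (6S)-6-bromo-7-chloro-7-methyl-3-oxooctanoate
Conditions: 4, NaH, THF, 0 °C; n-BuLi, 0 °C; then 3, −78 to −30 °C
Reagents that add atoms: none
Why: Alkylation of the acetoacetate dianion at its terminal carbon by SN2 displacement of the primary triflate at low temperature, which should be faster than attack on the secondary bromide or tertiary chloride; no stereocenter is formed or touched.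

**Step 4**
Reactants: 5 tert-butyl (6S)-6-bromo-7-chloro-7-methyl-3-oxooctanoate
Product: 6 tert-butyl (3S)-3-bromo-2,2-dimethyl-6-oxocyclohexane-1-carboxylate
Conditions: (CF3)2CHOH, 23 °C
Reagents that add atoms: none
Why: Solvolytic ionization of the tertiary chloride with neighbouring-bromine participation gives the bromonium ion without loss of configuration, and the enol carbon opens it at the tertiary carbon in a chair-like cation–olefin cyclization (6-endo opening, enol endocyclic), which forms ring A and keeps C10; the new C6 center is epimerizable and is erased in step 5.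

**Step 5**
Reactants: 6 tert-butyl (3S)-3-bromo-2,2-dimethyl-6-oxocyclohexane-1-carboxylate
Product: 8 (4S)-4-bromo-3,3-dimethyl-2-methylidenecyclohexan-1-one, via β-keto acid 7 (not isolated)
Conditions: TFA, CH2Cl2, 0 °C; then 37% aq. CH2O, Et2NH, THF, 0 to 23 °C
Reagents that add atoms: formaldehyde C=O
Why: Acidolysis of the tert-butyl ester followed by a decarboxylative Mannich reaction–elimination (α-methylenation of a β-keto acid) places the methylene group only at the carboxyl-bearing C6; C10 is not affected.

**Step 6**
Reactants: 8 (4S)-4-bromo-3,3-dimethyl-2-methylidenecyclohexan-1-one; 9 trimethyl(2-methylprop-2-en-1-yl)silane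
Product: 11 (2R,4S)-4-bromo-2-chloro-3,3-dimethyl-2-(3-methylbut-3-en-1-yl)cyclohexan-1-one, via titanium enolate 10 (not isolated)
Conditions: TiCl4, CH2Cl2, −78 °C; then NCS, −78 to −20 °C
Reagents that add atoms: N-chlorosuccinimide O=C1CCC(=O)N1Cl
Why: Hosomi–Sakurai conjugate allylation of the α-methylene ketone gives a regiodefined titanium enolate, whose electrophilic chlorination at C6 should occur axially through a chair-like transition state, trans to the equatorial C10 bromide (a cis approach would force a 1,3-diaxial Cl/Br contact) and with the side chain equatorial, which sets C6.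

**Step 7**
Reactants: 11 (2R,4S)-4-bromo-2-chloro-3,3-dimethyl-2-(3-methylbut-3-en-1-yl)cyclohexan-1-one; 12 allylmagnesium bromide
Product: 13 (1R,2R,4S)-4-bromo-2-chloro-3,3-dimethyl-2-(3-methylbut-3-en-1-yl)-1-(prop-2-en-1-yl)cyclohexan-1-ol
Conditions: THF–Et2O, −78 °C; sat. aq. NH4Cl, −78 °C
Reagents that add atoms: none
Why: Grignard 1,2-addition under polar Felkin–Anh control: the allyl group should enter anti to the axial C6–Cl bond, which sets C7 with allyl and chlorine trans-diaxial (hydroxyl cis to chlorine), the arrangement needed for the later 1,2-shift.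

**Step 8**
Reactants: 13 (1R,2R,4S)-4-bromo-2-chloro-3,3-dimethyl-2-(3-methylbut-3-en-1-yl)-1-(prop-2-en-1-yl)cyclohexan-1-ol
Product: 14 (1R,7R,9S)-9-bromo-7-chloro-4,8,8-trimethylbicyclo[5.4.0]undec-3-en-1-ol
Conditions: second-generation Grubbs catalyst (5 mol %), CH2Cl2, 40 °C
Reagents that add atoms: none
Why: Ring-closing metathesis between the allyl group and the 1,1-disubstituted alkene closes the cis-fused seven-membered ring (C7, C1–C6) with the trisubstituted C2=C3 alkene; the tertiary alcohol and chloride are tolerated and no stereocenter is touched.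

**Step 9**
Reactants: 14 (1R,7R,9S)-9-bromo-7-chloro-4,8,8-trimethylbicyclo[5.4.0]undec-3-en-1-ol
Product: 15 (1R,4S,6R,9R,10R)-4,10-dibromo-6-chloro-5,5,9-trimethyl-12-oxatricyclo[7.2.1.0(1,6)]dodecane
Conditions: NBS, MeCN, 0 °C
Reagents that add atoms: N-bromosuccinimide O=C1CCC(=O)N1Br
Why: Transannular bromoetherification: the C7 hydroxyl opens the bromonium ion at the tertiary C3 (5-endo mode, oxolane ring of an 8-oxabicyclo[3.2.1]octane), so the tether fixes oxygen at C3 on the side of the C7–O bond and anti addition places bromine at C2 trans to it, which sets C2 and C3.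

**Step 10**
Reactants: 15 (1R,4S,6R,9R,10R)-4,10-dibromo-6-chloro-5,5,9-trimethyl-12-oxatricyclo[7.2.1.0(1,6)]dodecane
Product: 17 (2R,3R,6S,10S)-2,10-dibromo-3-chloro-3,11,11-trimethylspiro[5.5]undecan-7-one, via chlorotitanium alkoxide 16 (not isolated)
Conditions: TiCl4 (0.5 equiv), CH2Cl2, −78 to −20 °C; aq. NaHCO3
Reagents that add atoms: none
Why: Proposed new method: TiCl4 should complex the bridging oxygen and ionize the tertiary C3–O bond with help from the anti C2 bromine (bromonium ion), the titanium-bound chloride then returning to C3 on the face that oxygen leaves, to give chlorotitanium alkoxide 16; in 16 the C7–C1 bond is antiperiplanar to the axial C6–Cl bond, so chloride abstraction by titanium with oxygen push moves C1 from C7 to C6 (semipinacol shift), which excises C7 as the ketone, turns the seven-membered ring (C7, C1–C6) into six-membered ring B and returns TiCl4. The closest known reaction types are the Lewis-acid cleavage of tertiary alkyl ethers to chlorides with neighbouring-halogen participation and the Tiffeneau-type halohydrin (semipinacol) ring contraction of fused bicycles to spiro ketones; their merger on a bridged bromo ether is not known. No ring is closed by cyclization: ring B arises by ring contraction through the 1,2-alkyl shift, while the oxolane bridge is opened. The spiro center C6 is set by inversion, C1 entering anti to the departing chloride, so it is controlled by the C6 and C7 centers of 15 (and through them by C10); C3 is set with retention by the bromonium ion, and C2 and C10 are carried through. The step needs ionization at C3–O and not at C7–O (only the C3 cation is bridged by bromine, a C7 cation would lie next to the electron-poor C6–Cl carbon), migration of C1 and not of C8 (only C1 is antiperiplanar to C6–Cl and its shift relieves cycloheptane strain), and it needs the neopentyl secondary C10 bromide and the C2 bromide to resist ionization or Grob-type fragmentation, which the low temperature and the far higher rate of the tertiary-chloride shift should secure.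

**Step 11**
Reactants: 17 (2R,3R,6S,10S)-2,10-dibromo-3-chloro-3,11,11-trimethylspiro[5.5]undecan-7-one
Product: 18 (2R,3R,6S,10S)-2,10-dibromo-3-chloro-3,11,11-trimethylspiro[5.5]undec-7-en-7-yl trifluoromethanesulfonate
Conditions: Tf2O, 2,6-di-tert-butyl-4-methylpyridine, CH2Cl2, 0 to 23 °C
Reagents that add atoms: trifluoromethanesulfonic anhydride O=S(=O)(OS(=O)(=O)C(F)(F)F)C(F)(F)F
Why: Enol triflate formation from a ketone that can enolize only towards C8, under non-basic conditions that avoid a C8 enolate able to displace the C10 bromide and that spare the tertiary chloride.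

**Step 12**
Reactants: 18 (2R,3R,6S,10S)-2,10-dibromo-3-chloro-3,11,11-trimethylspiro[5.5]undec-7-en-7-yl trifluoromethanesulfonate
Product: 19 (2R,3R,6R,10S)-2,10-dibromo-3-chloro-3,7,11,11-tetramethylspiro[5.5]undec-7-ene
Conditions: Me2Zn, Pd(PPh3)4 (5 mol %), THF, 50 °C
Reagents that add atoms: dimethylzinc C[Zn]C
Why: Negishi coupling of the enol triflate with dimethylzinc (oxidative addition of the C–OTf bond to zerovalent palladium should be much faster than that of the unactivated secondary bromides or the tertiary chloride) installs the C7 methyl group and fixes the C7=C8 alkene; no stereocenter is changed, and C6 changes descriptor only.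

**Compound list**

1 | 3-methylbut-2-en-1-ol (prenol) | CC(C)=CCO | starting material
2 | (2S)-2-bromo-3-chloro-3-methylbutan-1-ol | CC(C)(Cl)[C@@H](Br)CO | intermediate
3 | (2S)-2-bromo-3-chloro-3-methylbutyl trifluoromethanesulfonate | CC(C)(Cl)[C@@H](Br)COS(=O)(=O)C(F)(F)F | intermediate
4 | tert-butyl 3-oxobutanoate | CC(=O)CC(=O)OC(C)(C)C | starting material
5 | tert-butyl (6S)-6-bromo-7-chloro-7-methyl-3-oxooctanoate | CC(C)(Cl)[C@@H](Br)CCC(=O)CC(=O)OC(C)(C)C | intermediate
6 | tert-butyl (3S)-3-bromo-2,2-dimethyl-6-oxocyclohexane-1-carboxylate (C1 epimers and enol) | CC1(C)[C@@H](Br)CCC(=O)C1C(=O)OC(C)(C)C | intermediate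
7 | (3S)-3-bromo-2,2-dimethyl-6-oxocyclohexane-1-carboxylic acid | CC1(C)[C@@H](Br)CCC(=O)C1C(=O)O | intermediate
8 | (4S)-4-bromo-3,3-dimethyl-2-methylidenecyclohexan-1-one | CC1(C)[C@@H](Br)CCC(=O)C1=C | intermediate
9 | trimethyl(2-methylprop-2-en-1-yl)silane | CC(=C)C[Si](C)(C)C | starting material
10 | trichlorotitanium (4S)-4-bromo-3,3-dimethyl-2-(3-methylbut-3-en-1-yl)cyclohex-1-en-1-olate | CC1(C)[C@@H](Br)CCC(O[Ti](Cl)(Cl)Cl)=C1CCC(C)=C | intermediate
11 | (2R,4S)-4-bromo-2-chloro-3,3-dimethyl-2-(3-methylbut-3-en-1-yl)cyclohexan-1-one | CC1(C)[C@@H](Br)CCC(=O)[C@@]1(Cl)CCC(C)=C | intermediate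
12 | allylmagnesium bromide | C=CC[Mg]Br | starting material
13 | (1R,2R,4S)-4-bromo-2-chloro-3,3-dimethyl-2-(3-methylbut-3-en-1-yl)-1-(prop-2-en-1-yl)cyclohexan-1-ol | CC1(C)[C@@H](Br)CC[C@@](O)(CC=C)[C@@]1(Cl)CCC(C)=C | intermediate
14 | (1R,7R,9S)-9-bromo-7-chloro-4,8,8-trimethylbicyclo[5.4.0]undec-3-en-1-ol (cis-fused) | CC1(C)[C@@H](Br)CC[C@@]2(O)CC=C(C)CC[C@@]12Cl | intermediate
15 | (1R,4S,6R,9R,10R)-4,10-dibromo-6-chloro-5,5,9-trimethyl-12-oxatricyclo[7.2.1.0(1,6)]dodecane (C7–O–C3 bridged bromo ether) | CC1(C)[C@@H](Br)CC[C@@]2(O3)C[C@@H](Br)[C@@]3(C)CC[C@@]12Cl | intermediate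
16 | trichlorotitanium (1R,3R,4R,7R,9S)-3,9-dibromo-4,7-dichloro-4,8,8-trimethylbicyclo[5.4.0]undecan-1-olate | CC1(C)[C@@H](Br)CC[C@@]2(O[Ti](Cl)(Cl)Cl)C[C@@H](Br)[C@](C)(Cl)CC[C@@]12Cl | intermediate
17 | (2R,3R,6S,10S)-2,10-dibromo-3-chloro-3,11,11-trimethylspiro[5.5]undecan-7-one | O=C1CC[C@H](Br)C(C)(C)[C@@]12CC[C@@](C)(Cl)[C@H](Br)C2 | intermediate
18 | (2R,3R,6S,10S)-2,10-dibromo-3-chloro-3,11,11-trimethylspiro[5.5]undec-7-en-7-yl trifluoromethanesulfonate | FC(F)(F)S(=O)(=O)OC1=CC[C@H](Br)C(C)(C)[C@@]12CC[C@@](C)(Cl)[C@H](Br)C2 | intermediate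
19 | (2R,3R,6R,10S)-2,10-dibromo-3-chloro-3,7,11,11-tetramethylspiro[5.5]undec-7-ene | CC1=CC[C@H](Br)C(C)(C)[C@@]12CC[C@@](C)(Cl)[C@H](Br)C2 | target

**Step count**

Total: 12 steps. Longest linear sequence: 12 steps (from prenol; compounds 4, 9 and 12 are commercial and enter directly).

**Steps most likely to fail**

1. Step 10 (Proposed new method). What may go wrong: ionization at the wrong ether carbon, cationic rearrangement or fragmentation of the ring-opened intermediate, or loss of configuration at C3 by capture of an open cation.
 The fallback uses known reaction types, inverts the order of events, sets out from 14 and comes back at 17. A silver-assisted halohydrin semipinacol rearrangement of 14 (AgBF4, 2,6-di-tert-butylpyridine, CH2Cl2, −40 °C) should give (6S,10S)-10-bromo-3,11,11-trimethylspiro[5.5]undec-2-en-7-one F1 by the same antiperiplanar ring contraction. Meerwein–Ponndorf–Verley reduction (Al(Oi-Pr)3, i-PrOH, 80 °C; equilibrating, so the equatorial alcohol is expected) should give (6S,7S,10S)-10-bromo-3,11,11-trimethylspiro[5.5]undec-2-en-7-ol F2. Bromoetherification (NBS, MeCN, 0 °C) should then close the cineole-type ether (2R,3R,6S,7S,10S)-2,10-dibromo-3,7-epoxy-3,11,11-trimethylspiro[5.5]undecane F3, the C7 oxygen again fixing Br at C2 on the face away from C7. BCl3 (CH2Cl2, −78 °C) should open the tertiary C3–O bond with chloride and retention through the bromonium ion to (2R,3R,6S,7S,10S)-2,10-dibromo-3-chloro-3,11,11-trimethylspiro[5.5]undecan-7-ol F4, and Dess–Martin oxidation returns to 17.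

2. Step 7. What may go wrong: poor facial selectivity of the carbonyl addition, because attack anti to the C6–Cl bond is also the approach that passes the syn-axial C11 methyl group; the epimer cannot undergo the antiperiplanar shift.
 The fallback moves facial control from the substrate to the reagent: a chiral-diol-catalysed allylboration of ketone 11 (allyl–B(pin), 3,3′-disubstituted BINOL catalyst, t-BuOH, toluene), with the catalyst enantiomer chosen to place the allyl group trans to chlorine. It sets out from 11, comes back at 13 and makes no new compound F0.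

3. Step 6. What may go wrong: protonation instead of chlorination of the titanium enolate, or chlorination with poor face selectivity at C6.
 The fallback replaces the conjugate addition by C-alkylation and decarboxylative chlorination; it sets out from 6 and comes back at 11, so step 5 is also bypassed. Alkylation of 6 at the doubly activated carbon with 4-iodo-2-methylbut-1-ene (Cs2CO3, DMF) should give tert-butyl (3S)-3-bromo-2,2-dimethyl-1-(3-methylbut-3-en-1-yl)-6-oxocyclohexane-1-carboxylate F5. Acidolysis (TFA, CH2Cl2, 0 °C) should give (3S)-3-bromo-2,2-dimethyl-1-(3-methylbut-3-en-1-yl)-6-oxocyclohexane-1-carboxylic acid F6, and NCS should chlorinate the enol released on decarboxylation at C6, with the same axial preference, to give 11.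

**Further compounds**

F1 | step 10 | (6S,10S)-10-bromo-3,11,11-trimethylspiro[5.5]undec-2-en-7-one | O=C1CC[C@H](Br)C(C)(C)[C@@]12CCC(C)=CC2
F2 | step 10 | (6S,7S,10S)-10-bromo-3,11,11-trimethylspiro[5.5]undec-2-en-7-ol | O[C@H]1CC[C@H](Br)C(C)(C)[C@@]12CCC(C)=CC2
F3 | step 10 | (2R,3R,6S,7S,10S)-2,10-dibromo-3,7-epoxy-3,11,11-trimethylspiro[5.5]undecane | O1[C@H]2CC[C@H](Br)C(C)(C)[C@@]23CC[C@]1(C)[C@H](Br)C3
F4 | step 10 | (2R,3R,6S,7S,10S)-2,10-dibromo-3-chloro-3,11,11-trimethylspiro[5.5]undecan-7-ol | O[C@H]1CC[C@H](Br)C(C)(C)[C@@]12CC[C@@](C)(Cl)[C@H](Br)C2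
F0 | step 7 | none | none
F5 | step 6 | tert-butyl (3S)-3-bromo-2,2-dimethyl-1-(3-methylbut-3-en-1-yl)-6-oxocyclohexane-1-carboxylate | CC1(C)[C@@H](Br)CCC(=O)C1(CCC(C)=C)C(=O)OC(C)(C)C
F6 | step 6 | (3S)-3-bromo-2,2-dimethyl-1-(3-methylbut-3-en-1-yl)-6-oxocyclohexane-1-carboxylic acid | CC1(C)[C@@H](Br)CCC(=O)C1(CCC(C)=C)C(=O)O
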